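The morphan core is disconnected across C8–C5 and C9=C10 (Daphniphyllum numbering, given below). C8 is α to both the C1 lactam carbonyl and C9, and C10 is α to the C11 ketone, so a cyclopentanone β-keto amide whose nitrogen carries a limonene-derived chain (C6 stereocentre, methyl ketone, trisubstituted allylic acetate) should close lactam ring A by palladium-catalysed allylic alkylation at C5 and cyclohexene ring B by aldol condensation in one pot, which sets the vicinal quaternary centres. Ring-closing metathesis then gives the nine-membered ring C, a 6π-electrocyclisation gives ring E, and lactam-directed hydrogenation of a C14=C15 dienone ester sets the last two centres.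

Key step: step 13

Numbering: N; C1 lactam C=O; C2 CH(OH); C3, C4 CH2; C5 quaternary carbon bearing C21H2OAc; C6 CH; C7 NCH2; C8 quaternary carbon; C9=C10 alkene; C11 ketone; C12, C13 CH2; C14 CH(CO2Me); C15 CH; C16, C17 CH2; C18 CH(C20H3); C19 NCH2. Ring A: N, C1, C8, C5, C6, C7. Ring B: C5, C6, C12, C10, C9, C8. Ring C: N, C7, C6, C5, C4, C3, C2, C18, C19. Ring D: C8, C9, C15, C14, C13. Ring E: C9, C10, C11, C17, C16, C15.

Assumption: the Dieckmann closure of step 11 is taken to give mainly the 2,4-disubstituted cyclopentanone 19. C14 is carried as a mixture of epimers from 19 to 29 (it becomes sp2 in step 17 and is set in step 18), so the SMILES of these compounds leave it open.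

Step 1
Reactants: 1 (S)-4-benzyl-3-propanoyl-1,3-thiazolidine-2-thione; 2 acrolein
Product: 3 (S)-4-benzyl-3-[(2S,3R)-3-hydroxy-2-methylpent-4-enoyl]-1,3-thiazolidine-2-thione
Conditions: TiCl4 (1.05 equiv), i-Pr2NEt (1.1 equiv), N-methylpyrrolidin-2-one (2 equiv), CH2Cl2, -78 to 0 °C
Reagents that add atoms: none
Why: Titanium-enolate syn-aldol reaction (Evans-syn aldol type) in which the Z-enolate reacts through a closed chair transition state on the face opposite the benzyl group, setting the syn C18/C2 pair.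

Step 2
Reactants: 3 aldol adduct
Product: 4 (S)-4-benzyl-3-[(2S,3R)-3-(tert-butyldimethylsilyloxy)-2-methylpent-4-enoyl]-1,3-thiazolidine-2-thione
Conditions: t-BuMe2SiOTf, 2,6-lutidine, CH2Cl2, 0 °C
Reagents that add atoms: tert-butyldimethylsilyl trifluoromethanesulfonate, CC(C)(C)[Si](C)(C)OS(=O)(=O)C(F)(F)F
Why: Standard silylation of a secondary alcohol, which also blocks retro-aldol cleavage in the next step.

Step 3
Reactants: 4 silyl ether
Product: 5 (2S,3R)-3-(tert-butyldimethylsilyloxy)-2-methylpent-4-enal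
Conditions: i-Bu2AlH, CH2Cl2, -78 °C; Rochelle salt work-up
Reagents that add atoms: none
Why: N-Acyl thiazolidinethiones are reduced directly to aldehydes by i-Bu2AlH at low temperature without epimerisation of the α-centre.

Step 4
Reactants: 6 (+)-limonene 1,2-oxide ((4R), cis/trans mixture)
Product: 7 (3R)-6-oxo-3-(prop-1-en-2-yl)heptanal
Conditions: HIO4·2H2O, THF/H2O, 0 °C to rt
Reagents that add atoms: water, O
Why: Periodic acid hydrolyses the trisubstituted epoxide and cleaves the resulting glycol in one pot; the ring stereocentre (later C6) is untouched.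

Step 5
Reactants: 7 keto aldehyde
Product: 8 (3R)-6-oxo-3-(prop-1-en-2-yl)heptanoic acid
Conditions: NaClO2, NaH2PO4, 2-methylbut-2-ene, t-BuOH/H2O, 0 °C
Reagents that add atoms: sodium chlorite, [Na+].[O-]Cl=O
Why: Pinnick oxidation is selective for the aldehyde, and the scavenger protects the isopropenyl group from hypochlorite.

Step 6
Reactants: 8 keto acid
Product: 11 tert-butyl N-[(2S)-5-oxo-2-(prop-1-en-2-yl)hexyl]carbamate, via acyl azide 9 (not isolated), via isocyanate 10 (not isolated)
Conditions: (PhO)2P(O)N3, Et3N, toluene, rt then 80 °C; then t-BuOH, 90 °C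
Reagents that add atoms: diphenylphosphoryl azide, [N-]=[N+]=NP(=O)(Oc1ccccc1)Oc1ccccc1; tert-butanol, CC(C)(C)O
Why: Curtius rearrangement excises the carboxyl carbon and places nitrogen on C7, the migrating CH2 not being stereogenic.

Step 7
Reactants: 11 carbamate
Product: 12 tert-butyl N-[(2S)-2-(3-hydroxyprop-1-en-2-yl)-5-oxohexyl]carbamate
Conditions: SeO2 (0.3 equiv), t-BuOOH, CH2Cl2, rt
Reagents that add atoms: tert-butyl hydroperoxide, CC(C)(C)OO
Why: Catalytic selenium dioxide allylic oxidation (ene reaction, then [2,3]-shift) of a 1,1-disubstituted alkene should occur at the methyl group in preference to the methine, giving C21–OH.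

Step 8
Reactants: 12 allylic alcohol
Product: 13 tert-butyl N-[(2S)-2-[3-(tert-butyldiphenylsilyloxy)prop-1-en-2-yl]-5-oxohexyl]carbamate
Conditions: t-BuPh2SiCl, imidazole, CH2Cl2, rt
Reagents that add atoms: tert-butyl(chloro)diphenylsilane, CC(C)(C)[Si](Cl)(c1ccccc1)c1ccccc1
Why: Silylation of a primary alcohol with a group that survives the acidic carbamate cleavage of step 10.

Step 9
Reactants: 13 silyl ether; 14 (Z)-but-2-ene-1,4-diyl diacetate
Product: 15 allylic acetate BocNH-CH2-CH(CH2CH2COCH3)-C(CH2OSiPh2t-Bu)=CH-CH2OAc, (S) at the branch carbon, E/Z mixture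
Conditions: second-generation Hoveyda–Grubbs catalyst RuCl2(H2IMes)(=CH-C6H4-2-O-i-Pr) (10 mol %), 14 (4 equiv), CH2Cl2, 40 °C
Reagents that add atoms: none
Why: Olefin cross-metathesis of the 1,1-disubstituted alkene with an excess of the symmetrical diacetate; the alkene geometry is inconsequential because both isomers converge at the π-allyl stage of step 13.

Step 10
Reactants: 15 allylic acetate; 5 aldehyde
Product: 17 secondary amine bearing the (2R,3R)-3-(tert-butyldimethylsilyloxy)-2-methylpent-4-enyl group on nitrogen, via primary amine 16 (not isolated)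
Conditions: Me3SiOTf, 2,6-lutidine, CH2Cl2, 0 °C; MeOH; then 5, NaBH(OAc)3, ClCH2CH2Cl, rt
Reagents that add atoms: none
Why: Mild silyl-triflate cleavage of the Boc group spares the allylic acetate and silyl ethers, and reductive amination with NaBH(OAc)3 is selective for the aldehyde-derived iminium ion over the methyl ketone and does not epimerise C18.

Step 11
Reactants: 18 trimethyl butane-1,2,4-tricarboxylate
Product: 19 dimethyl 4-oxocyclopentane-1,3-dicarboxylate (racemic, diastereomer mixture, partly enolised)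
Conditions: NaOMe, MeOH/toluene, reflux; aq. HCl work-up
Reagents that add atoms: none
Why: Dieckmann condensation, in which the unhindered CH2CO2Me enolate attacks the remote ester to give the five-membered β-keto ester that becomes ring D.

Step 12
Reactants: 17 secondary amine; 19 β-keto ester
Product: 20 β-keto amide: N,N-disubstituted 4-(methoxycarbonyl)-2-oxocyclopentane-1-carboxamide (C8 and C14 epimers, E/Z mixture)
Conditions: DMAP (0.3 equiv), toluene, 110 °C, MeOH distilled off
Reagents that add atoms: none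
Why: Thermal DMAP-assisted transamidation is specific for the β-keto ester, so the isolated C14 ester is left in place.

Step 13
Reactants: 20 β-keto amide
Product: 22 tricyclic enone (rings A, B and D; C5 bears vinyl and CH2OSiPh2t-Bu, C10 bears acetyl; C14 epimers), via spiro-lactam diketone 21 (not isolated)
Conditions: Pd(PPh3)4 (5 mol %), DBU (3 equiv), toluene, 60 °C, then 110 °C
Reagents that add atoms: none
Why: Oxidative addition of zerovalent palladium to the allylic acetate gives the π-allyl complex spanning C5, C4 and the terminal CH2, and the DBU enolate of the β-keto amide attacks its fully substituted terminus C5 anti to palladium (intramolecular Tsuji–Trost alkylation), forming C8–C5 and leaving a vinyl group; on heating, DBU enolises the methyl ketone at C10, which adds to the C9 ketone and loses water by E1cB (aldol condensation, the second half of a Robinson annulation) to give C9=C10. The closest known reaction types are the 6-exo allylic alkylation of stabilised enolates and the aldol closure of 1,5-related diketones. Ring A closes in the 6-exo mode on the π-allyl unit, and ring B closes as a 6-(enolexo)-exo-trig aldol that is possible only when the C12 chain on C6 and the C9 carbonyl on C8 are cis, which creates the bicyclo[3.3.1] bridge. C8 and C5 are controlled by the limonene-derived C6 centre through a chair transition state in which the C12 chain, the π-allyl unit and the C9 carbonyl of the chelated U-shaped enolate are equatorial, which places vinyl on the lactam side and CH2OSi over ring B. The step needs attack at C5 instead of the unhindered allyl terminus (secured by the six- versus eight-membered ring and the planar amide tether) and aldol closure through C10 (a six-membered ring, whereas the C17 methyl group would give an eight-membered one).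

Step 14
Reactants: 22 tricyclic enone
Product: 23 tetracyclic methyl ketone with the nine-membered ring C closed and a (Z)-C3=C4 alkene
Conditions: second-generation Grubbs catalyst RuCl2(PCy3)(H2IMes)(=CHPh) (10 mol %), toluene (1 mM), 80 °C
Reagents that add atoms: none
Why: Ring-closing metathesis between the C5 vinyl group and the N-chain vinyl group, which the rigid bicycle holds on the same face; the tetrasubstituted enone is inert.

Step 15
Reactants: 23 methyl ketone
Product: 24 cross-conjugated dienone (C11 ketone bearing the C17=C16 vinyl group)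
Conditions: (CH2O)n, i-Pr2NH·CF3CO2H (1 equiv), CF3CO2H (0.1 equiv), THF, reflux
Reagents that add atoms: formaldehyde (as paraformaldehyde), C=O
Why: Mannich-type α-methylenation, regiospecific because the methyl group is the only enolisable α-position of the C11 ketone.

Step 16
Reactants: 24 dienone
Product: 27 pentacyclic enone with ring E closed (C14/C15 epimer mixture), via silyloxy triene 25 (not isolated), via cyclised silyl dienol ether 26 (not isolated)
Conditions: Me3SiOTf, Et3N, toluene, 0 °C, then 110 °C; 1 M HCl, THF, 0 °C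
Reagents that add atoms: none
Why: Soft enolisation at the only γ-position (C15) gives the 2-silyloxy triene C15=C9–C10=C11–C17=C16, locked s-cis by ring B, whose thermal disrotatory 6π-electrocyclisation forms C15–C16; mild hydrolysis returns the C9=C10 enone.

Step 17
Reactants: 27 pentacyclic enone
Product: 30 dienone ester with C9=C10 and C14=C15, via extended silyl dienol ether 28 (not isolated), via bromo enone 29 (not isolated)
Conditions: Me3SiCl, NaI, Et3N, MeCN, rt; N-bromosuccinimide, THF, -78 °C; DBU, rt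
Reagents that add atoms: none
Why: γ-Bromination of the thermodynamic dienol ether followed by dehydrobromination through the acidic C14–H (α to the ester) is the classical route to a linear 2,4-dienone, and it erases both ring-D stereocentres.

Step 18
Reactants: 30 dienone ester
Product: 31 bis-silyl ether of the target core, with cis H-14/H-15 and the C3–C4 bond saturated
Conditions: H2 (1 atm), [Ir(cod)(PCy3)(py)]PF6 (10 mol %), CH2Cl2, rt
Reagents that add atoms: none
Why: Homogeneous hydrogenation directed by the C1 lactam carbonyl on the lower face of ring D should add both hydrogens to C14=C15 syn from that face (opposite C5 and its CH2OSi group), while C9=C10 is shielded on both faces by the lactam bridge and C21; the disubstituted C3=C4 alkene is reduced as well.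

Step 19
Reactants: 31 bis-silyl ether
Product: 32 diol (C21–OH and C2–OH free)
Conditions: HF·pyridine, THF/pyridine, rt
Reagents that add atoms: none
Why: Fluoride-mediated cleavage of both silyl ethers under buffered conditions that leave the enone, ester and lactam untouched.

Step 20
Reactants: 32 diol
Product: 33 CNP0123592.1 (target)
Conditions: AcCl (1.05 equiv), 2,4,6-collidine, CH2Cl2, -78 °C
Reagents that add atoms: acetyl chloride, CC(=O)Cl
Why: Kinetically controlled acetylation distinguishes the primary C21 alcohol from the secondary C2 alcohol, which is flanked by the C18 methine in the nine-membered ring.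

Compound list
1 | (S)-4-benzyl-3-propanoyl-1,3-thiazolidine-2-thione | CCC(=O)N1[C@@H](Cc2ccccc2)CSC1=S | starting material
2 | acrolein | C=CC=O | starting material
3 | (S)-4-benzyl-3-[(2S,3R)-3-hydroxy-2-methylpent-4-enoyl]-1,3-thiazolidine-2-thione | C=C[C@@H](O)[C@H](C)C(=O)N1[C@@H](Cc2ccccc2)CSC1=S | intermediate
4 | tert-butyldimethylsilyl ether of 3 | C=C[C@@H](O[Si](C)(C)C(C)(C)C)[C@H](C)C(=O)N1[C@@H](Cc2ccccc2)CSC1=S | intermediate
5 | (2S,3R)-3-(tert-butyldimethylsilyloxy)-2-methylpent-4-enal | C=C[C@@H](O[Si](C)(C)C(C)(C)C)[C@H](C)C=O | intermediate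
6 | (+)-limonene 1,2-oxide, (4R), cis/trans mixture | CC12OC1C[C@@H](CC2)C(C)=C | starting material
7 | (3R)-6-oxo-3-(prop-1-en-2-yl)heptanal | O=CC[C@@H](CCC(C)=O)C(C)=C | intermediate
8 | (3R)-6-oxo-3-(prop-1-en-2-yl)heptanoic acid | OC(=O)C[C@@H](CCC(C)=O)C(C)=C | intermediate
9 | (3R)-6-oxo-3-(prop-1-en-2-yl)heptanoyl azide | [N-]=[N+]=NC(=O)C[C@@H](CCC(C)=O)C(C)=C | intermediate
10 | (5S)-6-isocyanato-5-(prop-1-en-2-yl)hexan-2-one | O=C=NC[C@@H](CCC(C)=O)C(C)=C | intermediate
11 | tert-butyl N-[(2S)-5-oxo-2-(prop-1-en-2-yl)hexyl]carbamate | CC(C)(C)OC(=O)NC[C@@H](CCC(C)=O)C(C)=C | intermediate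
12 | tert-butyl N-[(2S)-2-(3-hydroxyprop-1-en-2-yl)-5-oxohexyl]carbamate | CC(C)(C)OC(=O)NC[C@@H](CCC(C)=O)C(CO)=C | intermediate
13 | tert-butyl N-[(2S)-2-[3-(tert-butyldiphenylsilyloxy)prop-1-en-2-yl]-5-oxohexyl]carbamate | CC(C)(C)OC(=O)NC[C@@H](CCC(C)=O)C(CO[Si](c1ccccc1)(c1ccccc1)C(C)(C)C)=C | intermediate
14 | (Z)-but-2-ene-1,4-diyl diacetate | CC(=O)OC/C=C\COC(C)=O | starting material
15 | Boc-protected amino ketone with the C5 trisubstituted allylic acetate (E/Z mixture) | CC(C)(C)OC(=O)NC[C@@H](CCC(C)=O)C(CO[Si](c1ccccc1)(c1ccccc1)C(C)(C)C)=CCOC(C)=O | intermediate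
16 | primary amine from 15 | NC[C@@H](CCC(C)=O)C(CO[Si](c1ccccc1)(c1ccccc1)C(C)(C)C)=CCOC(C)=O | intermediate
17 | secondary amine: N-[(2R,3R)-3-(tert-butyldimethylsilyloxy)-2-methylpent-4-enyl] derivative of 16 | C=C[C@@H](O[Si](C)(C)C(C)(C)C)[C@H](C)CNC[C@@H](CCC(C)=O)C(CO[Si](c1ccccc1)(c1ccccc1)C(C)(C)C)=CCOC(C)=O | intermediate
18 | trimethyl butane-1,2,4-tricarboxylate | COC(=O)CCC(CC(=O)OC)C(=O)OC | starting material
19 | dimethyl 4-oxocyclopentane-1,3-dicarboxylate (racemic, diastereomer mixture) | COC(=O)C1CC(=O)C(C1)C(=O)OC | intermediate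
20 | β-keto amide from 17 and 19 (C8 and C14 epimers, E/Z mixture) | COC(=O)C1CC(=O)C(C1)C(=O)N(C[C@@H](C)[C@H](O[Si](C)(C)C(C)(C)C)C=C)C[C@@H](CCC(C)=O)C(CO[Si](c2ccccc2)(c2ccccc2)C(C)(C)C)=CCOC(C)=O | intermediate
21 | spiro-lactam diketone: ring A closed, C5 vinyl on the lactam side, C9 ketone and methyl ketone free (C14 epimers) | COC(=O)C1CC(=O)[C@@]2(C1)C(=O)N(C[C@@H](C)[C@H](O[Si](C)(C)C(C)(C)C)C=C)C[C@@H](CCC(C)=O)[C@]2(CO[Si](c3ccccc3)(c3ccccc3)C(C)(C)C)C=C | intermediate
22 | tricyclic enone: rings A, B and D, C9=C10, 10-acetyl, 5-vinyl (C14 epimers) | COC(=O)C1C[C@@]23C(=O)N(C[C@@H](C)[C@H](O[Si](C)(C)C(C)(C)C)C=C)C[C@@H](CC(C(C)=O)=C2C1)[C@]3(CO[Si](c4ccccc4)(c4ccccc4)C(C)(C)C)C=C | intermediate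
23 | tetracyclic methyl ketone with ring C closed, (Z)-C3=C4 (C14 epimers) | COC(=O)C1C[C@@]23C(=O)N4C[C@@H](CC(C(C)=O)=C2C1)[C@]3(CO[Si](c5ccccc5)(c5ccccc5)C(C)(C)C)/C=C\[C@@H](O[Si](C)(C)C(C)(C)C)[C@H](C)C4 | intermediate
24 | cross-conjugated dienone (C11 vinyl ketone; C14 epimers) | COC(=O)C1C[C@@]23C(=O)N4C[C@@H](CC(C(=O)C=C)=C2C1)[C@]3(CO[Si](c5ccccc5)(c5ccccc5)C(C)(C)C)/C=C\[C@@H](O[Si](C)(C)C(C)(C)C)[C@H](C)C4 | intermediate
25 | 11-trimethylsilyloxy triene C15=C9–C10=C11–C17=C16 | COC(=O)C1C[C@@]23C(=O)N4C[C@@H](CC(=C(O[Si](C)(C)C)C=C)C2=C1)[C@]3(CO[Si](c5ccccc5)(c5ccccc5)C(C)(C)C)/C=C\[C@@H](O[Si](C)(C)C(C)(C)C)[C@H](C)C4 | intermediate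
26 | ring-E cyclohexadiene trimethylsilyl dienol ether (C9=C10, C11=C17) | COC(=O)C1C[C@@]23C(=O)N4C[C@@H](CC5=C2C1CC=C5O[Si](C)(C)C)[C@]3(CO[Si](c6ccccc6)(c6ccccc6)C(C)(C)C)/C=C\[C@@H](O[Si](C)(C)C(C)(C)C)[C@H](C)C4 | intermediate
27 | pentacyclic enone, rings A–E (C14 and C15 epimers) | COC(=O)C1C[C@@]23C(=O)N4C[C@@H](CC5=C2C1CCC5=O)[C@]3(CO[Si](c6ccccc6)(c6ccccc6)C(C)(C)C)/C=C\[C@@H](O[Si](C)(C)C(C)(C)C)[C@H](C)C4 | intermediate
28 | extended trimethylsilyl dienol ether (C10=C11, C9=C15) | COC(=O)C1C[C@@]23C(=O)N4C[C@@H](CC5=C(O[Si](C)(C)C)CCC1=C25)[C@]3(CO[Si](c6ccccc6)(c6ccccc6)C(C)(C)C)/C=C\[C@@H](O[Si](C)(C)C(C)(C)C)[C@H](C)C4 | intermediate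
29 | 15-bromo enone | COC(=O)C1C[C@@]23C(=O)N4C[C@@H](CC5=C2C1(Br)CCC5=O)[C@]3(CO[Si](c6ccccc6)(c6ccccc6)C(C)(C)C)/C=C\[C@@H](O[Si](C)(C)C(C)(C)C)[C@H](C)C4 | intermediate
30 | dienone ester (C9=C10, C14=C15, (Z)-C3=C4) | COC(=O)C=1C[C@@]23C(=O)N4C[C@@H](CC5=C2C=1CCC5=O)[C@]3(CO[Si](c6ccccc6)(c6ccccc6)C(C)(C)C)/C=C\[C@@H](O[Si](C)(C)C(C)(C)C)[C@H](C)C4 | intermediate
31 | 21-O-tert-butyldiphenylsilyl, 2-O-tert-butyldimethylsilyl ether of the deacetyl target | COC(=O)[C@@H]1C[C@@]23C(=O)N4C[C@@H](CC5=C2[C@@H]1CCC5=O)[C@]3(CO[Si](c6ccccc6)(c6ccccc6)C(C)(C)C)CC[C@@H](O[Si](C)(C)C(C)(C)C)[C@H](C)C4 | intermediate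
32 | deacetyl target (2,21-diol) | COC(=O)[C@@H]1C[C@@]23C(=O)N4C[C@@H](CC5=C2[C@@H]1CCC5=O)[C@]3(CO)CC[C@@H](O)[C@H](C)C4 | intermediate
33 | CNP0123592.1, (2R,5R,6S,8R,14R,15R,18R) in the numbering used here | COC(=O)[C@@H]1C[C@@]23C(=O)N4C[C@@H](CC5=C2[C@@H]1CCC5=O)[C@]3(COC(C)=O)CC[C@@H](O)[C@H](C)C4 | target

Total step count: 20. Longest linear sequence: 16 steps (6 to 33 through steps 4–10 and 12–20).

Steps most likely to fail

Step 13. The enolate may attack the unhindered terminus of the π-allyl unit (eight-membered lactam), the facial selectivity at C5 may be poor, or the aldol may stall at the ketol; the cross-metathesis of step 9 that feeds it is also slow for a branched 1,1-disubstituted alkene. The fallback sets out from 13 and replaces the allyl electrophile by a Michael acceptor. Radical nitration of 13 (AgNO2, TEMPO, 1,2-dichloroethane, 70 °C) should give nitroalkene F1. Boc cleavage as in step 10 gives primary amine F2 (not isolated), and reductive amination with 5 gives secondary amine F3. Acylation with 19 as in step 12 gives nitroalkenyl β-keto amide F4. DBU in MeCN should then effect a reversible 6-exo-trig Michael addition of the β-keto amide to the nitroalkene (Michael adduct F5, not isolated) followed by the same aldol condensation, so that C8–C5 and C9=C10 are again formed in one operation, giving nitromethyl enone F6; diastereomers that cannot close ring B revert by retro-Michael reaction. A Nef reaction (NaOMe, then TiCl3 with NH4OAc buffer) gives aldehyde F7, and Wittig methylenation (Ph3P=CH2, THF, 0 °C) comes back to the route at 22.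

Step 16. Soft enolisation may give the dienol ether geometry that cannot cyclise, and the cross-conjugated dienone may undergo acid-induced 4π (Nazarov-type) closure or oligomerise. The fallback sets out from 23 and builds ring E by two polar bond formations. The extended silyl dienol ether F8 (not isolated; Me3SiCl, NaI, Et3N) should undergo a γ-selective vinylogous Mukaiyama aldol reaction with aqueous formaldehyde (Yb(OTf)3, THF) to give 15-hydroxymethyl enone F9. Iodination (I2, PPh3, imidazole) gives iodide F10. LiN(SiMe3)2 (THF, -78 to 0 °C) then forms the kinetic enolate at the C17 methyl group, which alkylates intramolecularly (6-exo-tet) and comes back to the route at 27.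

Step 18. Hydrogen may also be delivered to the C9=C10 enone, add 1,4 across the diene, or reach C14=C15 from the upper face. The fallback sets out from 30 and separates the two reductions. RhCl(PPh3)3 and H2 (benzene, rt) should reduce only the disubstituted C3=C4 alkene to give dihydro dienone ester F11. Copper hydride 1,4-reduction of the unsaturated ester ([(Ph3P)CuH]6, t-BuOH, toluene) should then deliver hydride to C15 from the open lower face, and kinetic protonation of the ester enolate at C14 anti to C16 gives the cis pair, coming back to the route at 31.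

Further compounds
F1 | step 13 | tert-butyl N-[(2S)-2-[3-(tert-butyldiphenylsilyloxy)-1-nitroprop-1-en-2-yl]-5-oxohexyl]carbamate | CC(C)(C)OC(=O)NC[C@@H](CCC(C)=O)C(CO[Si](c1ccccc1)(c1ccccc1)C(C)(C)C)=C[N+](=O)[O-]
F2 | step 13 | primary amine from F1 | NC[C@@H](CCC(C)=O)C(CO[Si](c1ccccc1)(c1ccccc1)C(C)(C)C)=C[N+](=O)[O-]
F3 | step 13 | secondary amine from F2 and 5 | C=C[C@@H](O[Si](C)(C)C(C)(C)C)[C@H](C)CNC[C@@H](CCC(C)=O)C(CO[Si](c1ccccc1)(c1ccccc1)C(C)(C)C)=C[N+](=O)[O-]
F4 | step 13 | nitroalkenyl β-keto amide | COC(=O)C1CC(=O)C(C1)C(=O)N(C[C@@H](C)[C@H](O[Si](C)(C)C(C)(C)C)C=C)C[C@@H](CCC(C)=O)C(CO[Si](c2ccccc2)(c2ccccc2)C(C)(C)C)=C[N+](=O)[O-]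
F5 | step 13 | Michael adduct (spiro-lactam diketone with C5 nitromethyl) | COC(=O)C1CC(=O)[C@@]2(C1)C(=O)N(C[C@@H](C)[C@H](O[Si](C)(C)C(C)(C)C)C=C)C[C@@H](CCC(C)=O)[C@]2(CO[Si](c3ccccc3)(c3ccccc3)C(C)(C)C)C[N+](=O)[O-]
F6 | step 13 | tricyclic enone with C5 nitromethyl | COC(=O)C1C[C@@]23C(=O)N(C[C@@H](C)[C@H](O[Si](C)(C)C(C)(C)C)C=C)C[C@@H](CC(C(C)=O)=C2C1)[C@]3(CO[Si](c4ccccc4)(c4ccccc4)C(C)(C)C)C[N+](=O)[O-]
F7 | step 13 | tricyclic enone with C5 formyl | COC(=O)C1C[C@@]23C(=O)N(C[C@@H](C)[C@H](O[Si](C)(C)C(C)(C)C)C=C)C[C@@H](CC(C(C)=O)=C2C1)[C@]3(CO[Si](c4ccccc4)(c4ccccc4)C(C)(C)C)C=O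
F8 | step 16 | extended trimethylsilyl dienol ether of 23 | COC(=O)C1C[C@@]23C(=O)N4C[C@@H](CC(=C(C)O[Si](C)(C)C)C2=C1)[C@]3(CO[Si](c5ccccc5)(c5ccccc5)C(C)(C)C)/C=C\[C@@H](O[Si](C)(C)C(C)(C)C)[C@H](C)C4
F9 | step 16 | 15-hydroxymethyl enone | COC(=O)C1C[C@@]23C(=O)N4C[C@@H](CC(C(C)=O)=C2C1CO)[C@]3(CO[Si](c5ccccc5)(c5ccccc5)C(C)(C)C)/C=C\[C@@H](O[Si](C)(C)C(C)(C)C)[C@H](C)C4
F10 | step 16 | 15-iodomethyl enone | COC(=O)C1C[C@@]23C(=O)N4C[C@@H](CC(C(C)=O)=C2C1CI)[C@]3(CO[Si](c5ccccc5)(c5ccccc5)C(C)(C)C)/C=C\[C@@H](O[Si](C)(C)C(C)(C)C)[C@H](C)C4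
F11 | step 18 | 3,4-dihydro dienone ester | COC(=O)C=1C[C@@]23C(=O)N4C[C@@H](CC5=C2C=1CCC5=O)[C@]3(CO[Si](c6ccccc6)(c6ccccc6)C(C)(C)C)CC[C@@H](O[Si](C)(C)C(C)(C)C)[C@H](C)C4
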